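A straight line through a log plot is a trap when two losses of different order share one substrate.

| setting | amber | red | flask |
|---|---|---|---|
| substrate | 0.020 M | 0.040 M | 0.020 M |
| remark | the very flask that is asked about, followed so far | run made earlier |  |
| time |  |  | 12 h |

| run | time / h | substrate / % | target / % | homo dimer / % |
|---|---|---|---|---|
| amber | 0.500 | 77 | 3 | 14 |
| amber | 1.00 | 63 | 0 | 23 |
| amber | 2.50 | 32 | 6 | 36 |
| amber | 6.00 | 11 | 9 | 44 |
| red | 1.50 | 33 | 5 | 46 |
| red | 4.00 | 14 | 6 | 56 |
| red | 8.00 | 5 | 7 | 55 |
| red | 12.0 | 2 | 10 | 58 |

(readings scatter by 1.5 percentage points)

- percent here means substrate units held: one homo dimer counts as two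

- substrate present at 12 h, in percent of the substrate charged
- target present at 12 h, in percent of the substrate charged
- homo dimer present at 12 h, in percent of the substrate charged

As a bench rule, I read one first-order constant from the amber run. From 0.500 h to 2.50 h it came to 0.439 h⁻¹, and from 2.50 h to 6.00 h to 0.305 h⁻¹, so it drifted down. I replaced each stretch of the curve by its mean substrate, 0.0109 M and 0.004300 M. I then split each constant into a fixed part and a part proportional to that mean. The two parts came out equal at 0.0107 M. I call this reading the crossover concentration: the substrate level at which first-order loss matches loss to homo dimer.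

The amber charge stood at 1.86 crossovers, so one constant failed at the start. At 6.00 h, substrate stood at 0.205 crossovers, and the rule could serve from there.

Summing the split over the run gives the overall selectivity for homo dimer:

share = 1 − (crossover / charge) × ln(1 + charge / crossover)

For amber, with the last few percent of substrate counted as used, this gave 43.5%. To check the mean, I took logarithmic means instead. The crossover moved to 0.0105 M, and the share to 44.1%. For the red charge, whose readings I had not used, the line gave 58.3% against the last red reading of 58%.

The forecast gave 2.5% substrate, 12% target and 46% homo dimer, reading “a first-order loss alongside second-order dimerisation”. Its homo dimer stood above mine.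

The amber flask gave 3.25% substrate, 10.7% target and 44.2% homo dimer at 12 h, so the forecast held on all three.

    substrate → intermediate A (k = 0.201 h⁻¹)
    intermediate A → intermediate B (k = 5.97 h⁻¹)
    intermediate B ⇌ target (K = 0.320, k = 0.978 h⁻¹)
    2 substrate → homo dimer (k = 9.71 M⁻¹ h⁻¹)
    target ⇌ isomer of the product (K = 0.760, k = 0.499 h⁻¹)

At 120 h the amber flask held 0% substrate and 44.3% homo dimer, against the 43.5% reckoned from its 1.86 crossovers. A neighbour flask had a charge of 0.012 M, which is 1.12 crossovers, and the same line gave 32.9%. At 12 h, that neighbour held 4.36% substrate and 33.5% homo dimer.

The numbers in the tables come from a simulation with made-up constants; scatter was added.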